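**Retrosynthetic overview**
1. Numbering: the carbocycle is bicyclo[4.2.0]octane, with C1 the fusion CH, C2 and C5 the two C–O carbons, C3=C4 the alkene, C6 the fusion C–Me, C7 the CH–Me and C8 the C(Me)–pyranone carbon. The plan rests on C2 of the 2,3-dioxabicyclo[2.2.2]oct-5-ene. C2 is tertiary and allylic, so its methyl group can be carried as an exocyclic C2=CH2 conjugated with C3=C4. The C2–O bond can then be made last, from a hydroperoxide already sitting on C5.
2. 24 ⇒ (C–Hg to C–H) organomercurial 23 ⇒ (mercury-induced closure of C5–OOH onto the diene, forming the C2–O bond and the peroxide ring) hydroperoxide 22 ⇒ (Schenck ene reaction) skipped diene 21.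
3. 21 ⇒ C2 carbinol 19 (oxidation, then methylenation). The pyranone ring ⇒ lactone 13 plus a β-keto ester dianion. C4=C5 ⇒ the C5 ketone through its enol triflate.
4. The cyclobutane and the oxolane ⇒ one intramolecular enone–alkene [2+2] photocycloaddition of (R)-4-crotyloxy enone 7. The C2–O tether relays C2 to C1, C6 and C8, C7 follows the convex face, and the C8 methyl enters through the lactone enolate. C2 itself comes from a CBS reduction.
5. Ring order: cyclohexene (bought) → cyclobutane plus oxolane (step 6) → pyranone (step 12; the oxolanone is opened in step 11) → 1,2-dioxane bridge (step 17).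

Key step: step 17

Remark: "convex face" (exo) means the face that carries C1–H and C6–Me, anti to C7/C8 on the six-membered ring, and "endo" is the opposite side. Commercial, mainly (E), crotyl bromide is assumed to be good enough, because the alkene geometry is lost in the triplet diradical of step 6.

Step 1
Reactants: 1 1,4-dioxaspiro[4.5]dec-6-en-8-one
Product: 2 [(6-methyl-1,4-dioxaspiro[4.5]dec-7-en-8-yl)oxy]trimethylsilane (racemic)
Conditions: MeMgBr, CuBr·SMe2 (10 mol %), Me3SiCl, HMPA, THF, −78 °C
Reagents that add atoms: methylmagnesium bromide C[Mg]Br; chlorotrimethylsilane C[Si](C)(C)Cl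
Why: Copper-catalysed conjugate addition of the Grignard reagent, accelerated by the chlorosilane, should put the future C6 methyl on the β-carbon next to the ketal and store the enolate regiospecifically as its silyl ether; the new stereocentre is racemic and disappears in step 2.

Step 2
Reactants: 2 [(6-methyl-1,4-dioxaspiro[4.5]dec-7-en-8-yl)oxy]trimethylsilane
Product: 3 6-methyl-1,4-dioxaspiro[4.5]dec-6-en-8-one
Conditions: Pd(OAc)2 (1.05 equiv), MeCN, 25 °C
Reagents that add atoms: none
Why: Saegusa–Ito oxidation: the palladium enolate formed from the regiodefined silyl enol ether can only lose the β-hydride of the methyl-bearing carbon, so the double bond should return between C1 and C6 and give the β-methyl enone without touching the ketal.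

Step 3
Reactants: 3 6-methyl-1,4-dioxaspiro[4.5]dec-6-en-8-one
Product: 4 (R)-6-methyl-1,4-dioxaspiro[4.5]dec-6-en-8-ol
Conditions: (S)-Me-CBS oxazaborolidine [(S)-1-methyl-3,3-diphenyltetrahydro-1H,3H-pyrrolo[1,2-c][1,3,2]oxazaborole] (15 mol %), catecholborane, toluene, −78 °C
Reagents that add atoms: none
Why: Corey–Bakshi–Shibata reduction: with the substituted alkenyl arm as the large group and the ring CH2 as the small group, the (S)-catalyst should deliver hydride to one carbonyl face and set C2 as (R), the stereocentre from which all others are relayed; catecholborane at low temperature avoids hydroboration of the alkene.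

Step 4
Reactants: 4 (R)-6-methyl-1,4-dioxaspiro[4.5]dec-6-en-8-ol; 5 (E)-1-bromobut-2-ene
Product: 6 (R)-8-[(E)-but-2-enyloxy]-6-methyl-1,4-dioxaspiro[4.5]dec-6-ene
Conditions: NaH, THF, 0 → 25 °C
Reagents that add atoms: none
Why: Williamson ether synthesis of the alkoxide on a primary allylic bromide; the C–O bond at C2 is not involved, so its configuration is kept, and the ketal tolerates the base.

Step 5
Reactants: 6 (R)-8-[(E)-but-2-enyloxy]-6-methyl-1,4-dioxaspiro[4.5]dec-6-ene
Product: 7 (R)-4-[(E)-but-2-enyloxy]-2-methylcyclohex-2-en-1-one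
Conditions: 1 M HCl (cat.), THF/H2O, 0 → 25 °C
Reagents that add atoms: water O
Why: Acid-catalysed ketal hydrolysis unmasks the C5 ketone and with it the 2-methyl enone chromophore; the allyl ether and the C2 stereocentre should survive these mild conditions.

Step 6
Reactants: 7 (R)-4-[(E)-but-2-enyloxy]-2-methylcyclohex-2-en-1-one
Product: 8 1,2-dimethyl-5-oxatricyclo[4.3.1.0^3,10]decan-9-one (cyclobutane C1–C6–C7–C8 cis-fused to the C5 cyclohexanone and to the oxolane C1–C2–O–CH2–C8; C1–H, C6–Me, C7–Me and C8–H convex)
Conditions: hν (366 nm, Pyrex), degassed MeCN (5 mM), 0 °C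
Reagents that add atoms: none
Why: Intramolecular enone–alkene [2+2] photocycloaddition through the enone triplet: the three-atom tether enforces five-membered closure first (C1–C8, rule of five) and then C6–C7, so the straight regioisomer should form; the tether on C2 allows addition only to the enone face syn to C2–O, which sets C1, C6 (cis fusion, methyl convex) and C8 (CH2O endo), while C7 is set at closure of the 1,4-diradical, where the methyl should avoid the cleft lined by C5=O and the oxolane CH2 and take the convex side next to C8–H.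

Step 7
Reactants: 8 1,2-dimethyl-5-oxatricyclo[4.3.1.0^3,10]decan-9-one
Product: 9 1,2-dimethyl-5-oxatricyclo[4.3.1.0^3,10]decane-4,9-dione (keto lactone)
Conditions: RuCl3·xH2O (5 mol %), NaIO4 (4 equiv), EtOAc/MeCN/H2O, 25 °C
Reagents that add atoms: sodium periodate [Na+].[O-]I(=O)(=O)=O
Why: Ruthenium tetroxide-catalysed oxidation of an ether to a lactone: the unhindered O–CH2 group is oxidised in preference to the tertiary O–CH at C2, the ketone and the saturated skeleton are inert, and no stereocentre is affected.

Step 8
Reactants: 9 1,2-dimethyl-5-oxatricyclo[4.3.1.0^3,10]decane-4,9-dione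
Product: 11 1,2,3,8-tetramethyl-5-oxatricyclo[4.3.1.0^3,10]decane-4,9-dione (C4 epimers; C8–Me convex), via dilithium bis-enolate 10 (not isolated)
Conditions: LiN(iPr)2 (1.0 then 1.1 equiv), THF, −78 → −40 °C; MeI, DMPU, −78 → −20 °C
Reagents that add atoms: iodomethane CI
Why: Ketone and lactone are deprotonated in turn, so that C5 is already an enolate when C8 is metalated, which blocks retro-Michael opening of the cyclobutane; double enolate alkylation should then place one methyl on C4 (epimers, erased in step 9) and one on C8, where only the convex face can be attacked because a trans-fused oxabicyclo[3.2.0]heptanone is out of reach, so C8 gets methyl exo and the acyl carbon endo.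

Step 9
Reactants: 11 1,2,3,8-tetramethyl-5-oxatricyclo[4.3.1.0^3,10]decane-4,9-dione
Product: 12 1,2,3,8-tetramethyl-4-oxo-5-oxatricyclo[4.3.1.0^3,10]dec-8-en-9-yl trifluoromethanesulfonate
Conditions: KN(SiMe3)2, THF, −78 °C; PhNTf2, −78 → 0 °C
Reagents that add atoms: N-phenylbis(trifluoromethanesulfonimide) O=S(=O)(N(c1ccccc1)S(=O)(=O)C(F)(F)F)C(F)(F)F
Why: C4–H is the only acidic proton left (C6 and C8 are quaternary), so O-sulfonylation of the potassium enolate should give a single tetrasubstituted enol triflate and remove the C4 stereocentre.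

Step 10
Reactants: 12 1,2,3,8-tetramethyl-4-oxo-5-oxatricyclo[4.3.1.0^3,10]dec-8-en-9-yl trifluoromethanesulfonate
Product: 13 1,2,3,8-tetramethyl-5-oxatricyclo[4.3.1.0^3,10]dec-8-en-4-one (alkene lactone, C4(Me)=C5H)
Conditions: Pd(OAc)2 (5 mol %), PPh3 (10 mol %), HCO2H, Bu3N, DMF, 60 °C
Reagents that add atoms: none
Why: Palladium-catalysed formate hydrogenolysis of an enol triflate (oxidative addition to zerovalent palladium, decarboxylation of the formate, reductive elimination) replaces C5–OTf by C5–H and fixes the trisubstituted alkene regiospecifically; the lactone and all stereocentres are untouched.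

Step 11
Reactants: 13 1,2,3,8-tetramethyl-5-oxatricyclo[4.3.1.0^3,10]dec-8-en-4-one; 14 methyl 2-methyl-3-oxopentanoate
Product: 16 methyl 5-(2-hydroxy-4,6,7,8-tetramethylbicyclo[4.2.0]oct-4-en-8-yl)-2,4-dimethyl-3,5-dioxopentanoate, via sodium lithium dianion 15 (not isolated)
Conditions: 14 (3 equiv), NaH then n-BuLi, THF, 0 °C; add 13, 0 → 25 °C; 1 M HCl
Reagents that add atoms: none
Why: γ-Acylation of a β-keto ester dianion (Claisen-type condensation): the more basic terminal carbanion should add to the strained lactone carbonyl, the only electrophile in 13, whose α-carbon C8 is quaternary and cannot be enolised; ring opening frees the C2 alkoxide, excess dianion deprotonates the product and stops further addition, and the chain stereocentres do not matter because they are lost in step 12.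

Step 12
Reactants: 16 methyl 5-(2-hydroxy-4,6,7,8-tetramethylbicyclo[4.2.0]oct-4-en-8-yl)-2,4-dimethyl-3,5-dioxopentanoate
Product: 17 4-hydroxy-6-(2-hydroxy-4,6,7,8-tetramethylbicyclo[4.2.0]oct-4-en-8-yl)-3,5-dimethyl-2H-pyran-2-one
Conditions: DBU, toluene, 60 °C
Reagents that add atoms: none
Why: Base-mediated cyclisation of a 3,5-dioxo ester: the enol oxygen of the C8 acyl group attacks the methyl ester in a six-membered lactonisation, and loss of methanol gives the conjugated 4-hydroxy-2-pyranone as the thermodynamic sink; the isolated alkene and the secondary alcohol are unaffected.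

Step 13
Reactants: 17 4-hydroxy-6-(2-hydroxy-4,6,7,8-tetramethylbicyclo[4.2.0]oct-4-en-8-yl)-3,5-dimethyl-2H-pyran-2-one
Product: 19 6-(2-hydroxy-4,6,7,8-tetramethylbicyclo[4.2.0]oct-4-en-8-yl)-2-methoxy-3,5-dimethyl-4H-pyran-4-one, via hydroxypyrylium triflate 18 (not isolated)
Conditions: MeOTf (1.2 equiv), CH2Cl2, 25 °C; aq NaHCO3
Reagents that add atoms: methyl trifluoromethanesulfonate COS(=O)(=O)C(F)(F)F
Why: Methylation of the neutral 4-hydroxy-2-pyranone by a hard alkylating agent takes place at its most nucleophilic site, the lactone carbonyl oxygen, and deprotonation of the salt in the bicarbonate wash should give the 2-methoxy-4-pyranone; the acid stays bound in the salt, and the hindered neutral C2–OH reacts much more slowly.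

Step 14
Reactants: 19 6-(2-hydroxy-4,6,7,8-tetramethylbicyclo[4.2.0]oct-4-en-8-yl)-2-methoxy-3,5-dimethyl-4H-pyran-4-one
Product: 20 2-methoxy-3,5-dimethyl-6-(4,6,7,8-tetramethyl-2-oxobicyclo[4.2.0]oct-4-en-8-yl)-4H-pyran-4-one
Conditions: Dess–Martin periodinane, NaHCO3, CH2Cl2, 0 °C
Reagents that add atoms: none
Why: Dess–Martin oxidation under bicarbonate buffer converts the secondary C2 alcohol into the ketone under non-enolising conditions, so C4=C5 should stay out of conjugation and C1 should not epimerise; the relay stereocentre C2 has done its work and is removed.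

Step 15
Reactants: 20 2-methoxy-3,5-dimethyl-6-(4,6,7,8-tetramethyl-2-oxobicyclo[4.2.0]oct-4-en-8-yl)-4H-pyran-4-one
Product: 21 2-methoxy-3,5-dimethyl-6-(4,6,7,8-tetramethyl-2-methylidenebicyclo[4.2.0]oct-4-en-8-yl)-4H-pyran-4-one (skipped diene)
Conditions: Zn, CH2Br2, TiCl4 (pre-aged), THF/CH2Cl2, 0 → 25 °C
Reagents that add atoms: dibromomethane BrCBr
Why: Lombardo methylenation: the non-basic gem-dizinc/titanium reagent methylenates easily enolised ketones without double-bond migration and leaves ester-type carbonyl groups, such as that of the pyranone, alone, which should give the 1,4-diene.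

Step 16
Reactants: 21 2-methoxy-3,5-dimethyl-6-(4,6,7,8-tetramethyl-2-methylidenebicyclo[4.2.0]oct-4-en-8-yl)-4H-pyran-4-one
Product: 22 6-(5-hydroperoxy-4,6,7,8-tetramethyl-2-methylidenebicyclo[4.2.0]oct-3-en-8-yl)-2-methoxy-3,5-dimethyl-4H-pyran-4-one (OOH on the convex face)
Conditions: O2, tetraphenylporphyrin (0.5 mol %), visible light, CH2Cl2, −20 °C
Reagents that add atoms: dioxygen O=O
Why: Schenck ene reaction: singlet oxygen attacks the electron-richer trisubstituted C4=C5 bond and must bind to C5, because all allylic hydrogens sit on substituents of C4; it comes from the convex face, since the other face is covered by the cyclobutane and its endo pyranone, and should take the doubly allylic, pseudoaxial C3–H on that face, which sets C5 with OOH anti to the cyclobutane and forms a C3=C4/C2=CH2 diene that is locked s-trans and so cannot add a second oxygen by [4+2].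

Step 17
Reactants: 22 6-(5-hydroperoxy-4,6,7,8-tetramethyl-2-methylidenebicyclo[4.2.0]oct-3-en-8-yl)-2-methoxy-3,5-dimethyl-4H-pyran-4-one
Product: 23 endoperoxide with an acetoxymercuriomethyl group on C2 (2,3-dioxabicyclo[2.2.2]oct-5-ene bridging C2 and C5 on the convex face, CH2HgOAc on the cyclobutane side)
Conditions: Hg(OAc)2 (1.05 equiv), CH2Cl2, 0 °C, dark
Reagents that add atoms: mercury diacetate CC(=O)O[Hg]OC(C)=O
Why: Divalent mercury binds the unhindered terminal CH2 of the exocyclic alkene, so the developing positive charge rests on C2, which is both tertiary and allylic. The outer oxygen of the pseudoaxial C5–OOH group reaches C2 across the ring and gives its proton to acetate, which makes the C2–O bond and leaves the C–HgOAc bond on the future methyl carbon. The closest known reaction type is the intramolecular peroxymercuration of unsaturated hydroperoxides, by which cyclohex-3-enyl hydroperoxide is closed to a 2,3-dioxabicyclo[2.2.2]octane. The closure is 6-exo-trig with respect to C2=CH2 and forms the one new peroxide ring, which reads as a 1,2-dioxane through C1–C6 and as a 3,6-dihydro-1,2-dioxine through C3=C4. The new stereocentre C2 is dictated by C5, because a two-atom O–O bridge can span the ring only on the face where the hydroperoxide already stands, so oxygen enters convex and the mercuriomethyl group is turned toward the cyclobutane. The step needs C2 rather than C4 as the site of capture, which ring size secures because closure at C4 would require a 1,2-dioxetane, and it needs attack on the 1,1-disubstituted rather than the trisubstituted alkene, which is secured by the crowding of C3=C4 between C4–Me and C5 and by working without strong acid so that Hock-type cleavage stays slow.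

Step 18
Reactants: 23 endoperoxide with an acetoxymercuriomethyl group on C2
Product: 24 CNP0183511.1 (target endoperoxide)
Conditions: Bu3SnH (3 equiv), CH2Cl2, −20 °C
Reagents that add atoms: none
Why: Radical-chain hydridodemercuration: the tin hydride turns C–HgOAc into C–HgH, which loses mercury to a primary β-peroxyalkyl radical, and a large excess of fast hydrogen donor at low temperature should trap this radical before it attacks the O–O bond; the neutral medium also spares C5–H from base-induced Kornblum–DeLaMare cleavage, and no stereocentre is touched.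

**Compound list**
1 | 1,4-dioxaspiro[4.5]dec-6-en-8-one | O=C1C=CC2(CC1)OCCO2 | starting material
2 | [(6-methyl-1,4-dioxaspiro[4.5]dec-7-en-8-yl)oxy]trimethylsilane (racemic) | C[Si](C)(C)OC1=CC(C)C2(CC1)OCCO2 | intermediate
3 | 6-methyl-1,4-dioxaspiro[4.5]dec-6-en-8-one | CC1=CC(=O)CCC12OCCO2 | intermediate
4 | (R)-6-methyl-1,4-dioxaspiro[4.5]dec-6-en-8-ol | O[C@H]1C=C(C)C2(CC1)OCCO2 | intermediate
5 | (E)-1-bromobut-2-ene (crotyl bromide) | C/C=C/CBr | starting material
6 | (R)-8-[(E)-but-2-enyloxy]-6-methyl-1,4-dioxaspiro[4.5]dec-6-ene | C/C=C/CO[C@H]1C=C(C)C2(CC1)OCCO2 | intermediate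
7 | (R)-4-[(E)-but-2-enyloxy]-2-methylcyclohex-2-en-1-one | C/C=C/CO[C@H]1C=C(C)C(=O)CC1 | intermediate
8 | 1,2-dimethyl-5-oxatricyclo[4.3.1.0^3,10]decan-9-one (photoadduct) | C1[C@H]2[C@H](C)[C@@]3(C)C(=O)CC[C@@H](O1)[C@@H]23 | intermediate
9 | 1,2-dimethyl-5-oxatricyclo[4.3.1.0^3,10]decane-4,9-dione (keto lactone) | O=C1[C@H]2[C@H](C)[C@@]3(C)C(=O)CC[C@@H](O1)[C@@H]23 | intermediate
10 | dilithium bis-enolate of 9 (C4=C5–OLi and C8=C(OLi)O), not isolated | [Li]OC1=C2[C@H](C)[C@@]3(C)C(O[Li])=CC[C@@H](O1)[C@@H]23 | intermediate
11 | 1,2,3,8-tetramethyl-5-oxatricyclo[4.3.1.0^3,10]decane-4,9-dione (C4 epimers) | O=C1[C@@]2(C)[C@H](C)[C@@]3(C)C(=O)C(C)C[C@@H](O1)[C@@H]23 | intermediate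
12 | 1,2,3,8-tetramethyl-4-oxo-5-oxatricyclo[4.3.1.0^3,10]dec-8-en-9-yl trifluoromethanesulfonate | O=C1[C@@]2(C)[C@H](C)[C@@]3(C)C(OS(=O)(=O)C(F)(F)F)=C(C)C[C@@H](O1)[C@@H]23 | intermediate
13 | 1,2,3,8-tetramethyl-5-oxatricyclo[4.3.1.0^3,10]dec-8-en-4-one (alkene lactone) | O=C1[C@@]2(C)[C@H](C)[C@@]3(C)C=C(C)C[C@@H](O1)[C@@H]23 | intermediate
14 | methyl 2-methyl-3-oxopentanoate | CCC(=O)C(C)C(=O)OC | starting material
15 | sodium lithium dianion of 14, not isolated | C[CH-]C([O-])=C(C)C(=O)OC.[Na+].[Li+] | intermediate
16 | methyl 5-(2-hydroxy-4,6,7,8-tetramethylbicyclo[4.2.0]oct-4-en-8-yl)-2,4-dimethyl-3,5-dioxopentanoate (chain centres undefined) | COC(=O)C(C)C(=O)C(C)C(=O)[C@@]2(C)[C@H](C)[C@@]3(C)C=C(C)C[C@@H](O)[C@@H]23 | intermediate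
17 | 4-hydroxy-2-pyranone carbinol | O=c1oc([C@@]2(C)[C@H](C)[C@@]3(C)C=C(C)C[C@@H](O)[C@@H]23)c(C)c(O)c1C | intermediate
18 | 4-hydroxy-2-methoxypyrylium triflate of 17, not isolated | COc1[o+]c([C@@]2(C)[C@H](C)[C@@]3(C)C=C(C)C[C@@H](O)[C@@H]23)c(C)c(O)c1C.[O-]S(=O)(=O)C(F)(F)F | intermediate
19 | 2-methoxy-4-pyranone carbinol (C2–OH on the cyclobutane face) | COc1oc([C@@]2(C)[C@H](C)[C@@]3(C)C=C(C)C[C@@H](O)[C@@H]23)c(C)c(=O)c1C | intermediate
20 | β,γ-unsaturated C2 ketone | COc1oc([C@@]2(C)[C@H](C)[C@@]3(C)C=C(C)CC(=O)[C@@H]23)c(C)c(=O)c1C | intermediate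
21 | skipped diene (C2=CH2, C4=C5) | COc1oc([C@@]2(C)[C@H](C)[C@@]3(C)C=C(C)CC(=C)[C@@H]23)c(C)c(=O)c1C | intermediate
22 | C5 hydroperoxide of the 2-methylidenebicyclo[4.2.0]oct-3-ene pyranone | COc1oc([C@@]2(C)[C@H](C)[C@@]3(C)[C@H](OO)C(C)=CC(=C)[C@@H]23)c(C)c(=O)c1C | intermediate
23 | endoperoxide with an acetoxymercuriomethyl group on C2 | COc1oc([C@@]2(C)[C@H](C)[C@@]3(C)[C@@H]4OO[C@@](C[Hg]OC(C)=O)(C=C4C)[C@@H]23)c(C)c(=O)c1C | intermediate
24 | CNP0183511.1 | COc1oc([C@@]2(C)[C@H](C)[C@@]3(C)[C@@H]4OO[C@@](C)(C=C4C)[C@@H]23)c(C)c(=O)c1C | target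

**Totals**
Total step count: 18. Longest linear sequence: 18 steps (1 → 24). Compounds 5 and 14 are bought.

**Steps most likely to fail**

Step 17 (key step).
- What may go wrong: mercuration of the trisubstituted C3=C4 bond, or acetate capture of the allyl cation instead of ring closure. The dienyl hydroperoxide may also break down under metal or acid (Hock-type cleavage, dehydration at C5) before the C2–O bond forms.
- Fallback: the peroxide is brought in by cycloaddition rather than by cyclisation, setting out from 21. RhCl3·3H2O (cat.) in EtOH at 60 °C should move the exocyclic double bond into the ring and into conjugation, giving the 2,4,6,7,8-pentamethylbicyclo[4.2.0]octa-2,4-dien-8-yl pyranone F1. Sensitised photooxygenation (O2, tetraphenylporphyrin, visible light, CH2Cl2, 0 °C) should then add singlet oxygen across C2 and C5 from the convex face in a [4+2] reaction. The fallback comes back to the route at 24.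

Step 16.
- What may go wrong: hydrogen abstraction from the C4 methyl group instead of from C3 (loss of regiocontrol at the perepoxide stage), or sluggish attack next to quaternary C6 with over-oxidation of the product diene.
- Fallback: oxygen is tied to C5 by a cycloaddition to an electron-rich dienol ether, so no choice of allylic hydrogen arises. It sets out from 20. t-BuMe2SiOTf and Et3N should give the C2 tert-butyldimethylsilyl dienol ether F2. Singlet oxygen should add across C2 and C5 from the convex face, and methanol should open the silyl peroxyketal to the C5-hydroperoxy C3-en-2-one F3. 2-Methoxypropene with pyridinium tosylate should mask it as the 2-methoxyprop-2-yl perketal F4. Salt-free Ph3P=CH2 at −78 °C should methylenate the enone, which can no longer deconjugate, to the methylidene perketal F5. Aqueous acetic acid should release the hydroperoxide, and the fallback comes back to the route at 22.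

Step 11.
- What may go wrong: slow addition of the bulky secondary carbanion to the neopentyl-type lactone carbonyl, so that proton transfer wins, and re-closure of the freed C2 hydroxyl onto the new ketone in later handling.
- Fallback: the chain is added in two smaller pieces and the hydroxyl is removed early. It sets out from 13. EtLi at −78 °C should open the lactone to the C8 propanoyl C2 carbinol F6. Dess–Martin periodinane should give the C2 ketone propanoyl compound F7. Zn/CH2Br2/TiCl4 should methylenate only the unhindered C2 ketone, giving the skipped-diene ethyl ketone F8. LiN(SiMe3)2 and then methyl 3-chloro-2-methyl-3-oxopropanoate should acylate the unhindered enolate carbon to the skipped-diene 3,5-dioxo ester F9. DBU should close it to the skipped-diene 4-hydroxy-2-pyranone F10, and MeOTf followed by a bicarbonate wash should methylate it. The fallback comes back to the route at 21.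

**Further compounds**
F1 | step 17 | 2,4,6,7,8-pentamethylbicyclo[4.2.0]octa-2,4-dien-8-yl pyranone | COc1oc([C@@]2(C)[C@H](C)[C@@]3(C)C=C(C)C=C(C)[C@@H]23)c(C)c(=O)c1C
F2 | step 16 | C2 tert-butyldimethylsilyl dienol ether | COc1oc([C@@]2(C)[C@H](C)[C@@]3(C)C=C(C)C=C(O[Si](C)(C)C(C)(C)C)[C@@H]23)c(C)c(=O)c1C
F3 | step 16 | C5-hydroperoxy C3-en-2-one | COc1oc([C@@]2(C)[C@H](C)[C@@]3(C)[C@H](OO)C(C)=CC(=O)[C@@H]23)c(C)c(=O)c1C
F4 | step 16 | 2-methoxyprop-2-yl perketal | COc1oc([C@@]2(C)[C@H](C)[C@@]3(C)[C@H](OOC(C)(C)OC)C(C)=CC(=O)[C@@H]23)c(C)c(=O)c1C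
F5 | step 16 | methylidene perketal | COc1oc([C@@]2(C)[C@H](C)[C@@]3(C)[C@H](OOC(C)(C)OC)C(C)=CC(=C)[C@@H]23)c(C)c(=O)c1C
F6 | step 11 | C8 propanoyl C2 carbinol | CCC(=O)[C@@]2(C)[C@H](C)[C@@]3(C)C=C(C)C[C@@H](O)[C@@H]23
F7 | step 11 | C2 ketone propanoyl compound | CCC(=O)[C@@]2(C)[C@H](C)[C@@]3(C)C=C(C)CC(=O)[C@@H]23
F8 | step 11 | skipped-diene ethyl ketone | CCC(=O)[C@@]2(C)[C@H](C)[C@@]3(C)C=C(C)CC(=C)[C@@H]23
F9 | step 11 | skipped-diene 3,5-dioxo ester | COC(=O)C(C)C(=O)C(C)C(=O)[C@@]2(C)[C@H](C)[C@@]3(C)C=C(C)CC(=C)[C@@H]23
F10 | step 11 | skipped-diene 4-hydroxy-2-pyranone | O=c1oc([C@@]2(C)[C@H](C)[C@@]3(C)C=C(C)CC(=C)[C@@H]23)c(C)c(O)c1C
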